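**Retrosynthetic overview**

1. Target ⇒ removal of two phenolic MOM groups ⇒ protonolysis of a C1–boron bond. The boron on benzylic C1 is a traceless tether that first holds the aryl ring and the C1=C2 vinyl unit together.
2. Key disconnection C2–C3, with the ring-carbon–C1 bond made in the same operation: a three-component nickel-catalysed conjunctive coupling of 3,5-bis(methoxymethoxy)phenyllithium, vinylboronic acid pinacol ester and the complete C15 iodide (7S,9Z)-15-iodopentadec-9-en-7-ol.
3. C15 iodide ⇒ Finkelstein exchange and Lindlar reduction (Z-C8=C9) ⇒ (7S)-15-chloropentadec-9-yn-7-ol ⇒ 7-chlorohept-1-yne + (S)-1,2-epoxyoctane (C11 stereocentre bought); 7-chlorohept-1-yne ⇒ 1-bromo-5-chloropentane + lithium acetylide.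
4. Enabling feature: ring carbon C5 of the benzene-1,3-diol, benzylic C1 and C2 form an unfunctionalised aryl–CH2–CH2–alkyl unit, which is a 1,2-dicarbofunctionalised ethylene. Boron ends on benzylic C1, where the aromatic ring makes C–B protonolysis easy.
5. Rings: none is constructed. The benzene ring is carried from 5-bromobenzene-1,3-diol; the dioxaborolane ring of the tether enters intact and leaves in step 7.

Key step: step 6

Assumption: the target is the (11S) alcohol with an (8Z) olefin, and (S)-1,2-epoxyoctane of high enantiomeric purity is taken as purchased.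

**Route**

Step 1
Reactants: 1 1-bromo-5-chloropentane; 2 lithium acetylide–ethylenediamine complex
Product: 3 7-chlorohept-1-yne
Conditions: DMSO, 15 °C → rt
Reagents that add atoms: none
Why: SN2 alkylation of an acetylide, in which bromide is displaced far faster than chloride in DMSO, so mono-alkylation at the C–Br end should give the ω-chloro terminal alkyne (no stereocentre involved).

Step 2
Reactants: 3 7-chlorohept-1-yne; 4 (S)-1,2-epoxyoctane
Product: 6 (7S)-15-chloropentadec-9-yn-7-ol, via lithium acetylide 5 (not isolated)
Conditions: 3, n-BuLi, THF, −78 °C; BF3·OEt2; then 4, −78 °C; aq NH4Cl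
Reagents that add atoms: none
Why: Yamaguchi–Hirao alkynylation (BF3-promoted SN2 opening of a terminal epoxide by a lithium acetylide) attacks the unsubstituted CH2 of 4, so the C–O bond at the stereocentre is never broken and the (S) configuration of the epoxide becomes the (S)-carbinol (C11 of the target), while the primary chloride is inert at −78 °C.

Step 3
Reactants: 6 (7S)-15-chloropentadec-9-yn-7-ol
Product: 7 (7S,9Z)-15-chloropentadec-9-en-7-ol
Conditions: H2 (1 atm), Lindlar catalyst (Pd/CaCO3, Pb-poisoned), quinoline, EtOAc, rt
Reagents that add atoms: none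
Why: Lindlar semihydrogenation delivers H2 syn on poisoned palladium, so the internal alkyne should give the Z-alkene (C8=C9 of the target) and stop there, leaving the primary chloride and the free alcohol untouched.

Step 4
Reactants: 7 (7S,9Z)-15-chloropentadec-9-en-7-ol
Product: 8 (7S,9Z)-15-iodopentadec-9-en-7-ol
Conditions: NaI (5 equiv), NaHCO3 (cat.), butan-2-one, 80 °C
Reagents that add atoms: sodium iodide, [Na+].[I-]
Why: Finkelstein halide exchange (SN2, driven by precipitation of NaCl) should turn the primary chloride into the iodide needed for nickel activation without touching the secondary alcohol or the Z-alkene.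

Step 5
Reactants: 9 5-bromobenzene-1,3-diol
Product: 10 1-bromo-3,5-bis(methoxymethoxy)benzene
Conditions: MOMCl (3 equiv), i-Pr2NEt (4 equiv), CH2Cl2, 0 °C → rt
Reagents that add atoms: chloromethyl methyl ether, COCCl
Why: Williamson-type O-alkylation of both phenols gives acetal protection that survives tert-butyllithium, the boronate chemistry and fluoride and is later removed by mild acid.

Step 6
Reactants: 10 1-bromo-3,5-bis(methoxymethoxy)benzene; 11 4,4,5,5-tetramethyl-2-vinyl-1,3,2-dioxaborolane (vinylboronic acid pinacol ester); 8 (7S,9Z)-15-iodopentadec-9-en-7-ol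
Product: 14 (7S,9Z)-17-[3,5-bis(methoxymethoxy)phenyl]-17-(4,4,5,5-tetramethyl-1,3,2-dioxaborolan-2-yl)heptadec-9-en-7-ol (both C17 epimers), via aryllithium 12 (not isolated), via boron ate complex 13 (not isolated)
Conditions: 10, t-BuLi (2.0 equiv), Et2O, −78 °C; then 11, −78 °C → rt; solvent exchange to THF; then 8 (0.7 equiv), NiBr2·glyme (10 mol %), rac-trans-N,N′-dimethylcyclohexane-1,2-diamine (12 mol %), THF/DMSO, rt, degassed
Reagents that add atoms: none
Why: Nickel(I) abstracts iodine from 8 and the resulting primary alkyl (radical or alkylnickel) attacks the terminal vinyl carbon of ate complex 13 (future C2), forging C2–C3, while the aryl group shifts from boron to the adjacent carbon (1,2-metallate rearrangement, future C1) and nickel is turned over. The closest known reaction type is the nickel-catalysed conjunctive cross-coupling of vinylboron ate complexes with unactivated alkyl iodides, related to the radical–polar crossover of vinyl boronates. No ring is closed, and the dioxaborolane ring enters intact. The only new stereocentre, boron-bearing C1, is deliberately left uncontrolled (racemic ligand) because both epimers converge to CH2 in step 7, whereas C11 (S) and the Z-olefin are remote and not engaged. The step needs conjunctive three-component selectivity over direct aryl–alkyl coupling, β-hydride elimination and 6-exo radical cyclisation onto C8=C9: the four-coordinate pinacol boronate resists transmetalation, aryl is the best migrating group, and a hept-6-enyl-type radical should cyclise much more slowly than it is captured. The free hydroxyl should be tolerated because no organolithium remains once 13 is formed and a tetracoordinate boronate is not basic enough to be protonated by an alcohol.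

Step 7
Reactants: 14 (7S,9Z)-17-[3,5-bis(methoxymethoxy)phenyl]-17-(4,4,5,5-tetramethyl-1,3,2-dioxaborolan-2-yl)heptadec-9-en-7-ol
Product: 15 (7S,9Z)-17-[3,5-bis(methoxymethoxy)phenyl]heptadec-9-en-7-ol
Conditions: TBAF·3H2O (3 equiv), THF, 50 °C, argon
Reagents that add atoms: none
Why: Fluoride-promoted protodeboronation of a benzylic pinacol boronic ester, in which fluoride adds to boron and the C1–B bond, activated by the adjacent aromatic ring, is protonolysed by the water of hydration, should erase the temporary stereocentre (both epimers give the same CH2) without touching MOM ethers, alcohol or Z-alkene.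

Step 8
Reactants: 15 (7S,9Z)-17-[3,5-bis(methoxymethoxy)phenyl]heptadec-9-en-7-ol
Product: 16 5-[(8Z,11S)-11-hydroxyheptadec-8-en-1-yl]benzene-1,3-diol
Conditions: 3 M aq HCl/MeOH (1:10), 40 °C
Reagents that add atoms: none
Why: Acid-catalysed acetal cleavage (transacetalisation to methanol) should free both phenols, while dilute methanolic HCl neither ionises the secondary homoallylic alcohol nor isomerises the Z-alkene, so C11 (S) and the olefin geometry are retained.

**Compound list**

1 | 1-bromo-5-chloropentane | ClCCCCCBr | starting material
2 | lithium acetylide–ethylenediamine complex | [Li]C#C.NCCN | starting material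
3 | 7-chlorohept-1-yne | C#CCCCCCCl | intermediate
4 | (S)-1,2-epoxyoctane [(2S)-2-hexyloxirane] | CCCCCC[C@H]1CO1 | starting material
5 | (7-chlorohept-1-yn-1-yl)lithium (not isolated) | [Li]C#CCCCCCCl | intermediate
6 | (7S)-15-chloropentadec-9-yn-7-ol | CCCCCC[C@H](O)CC#CCCCCCCl | intermediate
7 | (7S,9Z)-15-chloropentadec-9-en-7-ol | CCCCCC[C@H](O)C/C=C\CCCCCCl | intermediate
8 | (7S,9Z)-15-iodopentadec-9-en-7-ol | CCCCCC[C@H](O)C/C=C\CCCCCI | intermediate
9 | 5-bromobenzene-1,3-diol | Oc1cc(O)cc(Br)c1 | starting material
10 | 1-bromo-3,5-bis(methoxymethoxy)benzene | COCOc1cc(Br)cc(OCOC)c1 | intermediate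
11 | 4,4,5,5-tetramethyl-2-vinyl-1,3,2-dioxaborolane | C=CB1OC(C)(C)C(C)(C)O1 | starting material
12 | [3,5-bis(methoxymethoxy)phenyl]lithium (not isolated) | [Li]c1cc(OCOC)cc(OCOC)c1 | intermediate
13 | lithium [3,5-bis(methoxymethoxy)phenyl](ethenyl)(pinacolato)borate (not isolated) | [Li+].C=C[B-]1(c2cc(OCOC)cc(OCOC)c2)OC(C)(C)C(C)(C)O1 | intermediate
14 | (7S,9Z)-17-[3,5-bis(methoxymethoxy)phenyl]-17-(4,4,5,5-tetramethyl-1,3,2-dioxaborolan-2-yl)heptadec-9-en-7-ol (both C17 epimers) | CCCCCC[C@H](O)C/C=C\CCCCCCC(B1OC(C)(C)C(C)(C)O1)c1cc(OCOC)cc(OCOC)c1 | intermediate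
15 | (7S,9Z)-17-[3,5-bis(methoxymethoxy)phenyl]heptadec-9-en-7-ol | CCCCCC[C@H](O)C/C=C\CCCCCCCc1cc(OCOC)cc(OCOC)c1 | intermediate
16 | 5-[(8Z,11S)-11-hydroxyheptadec-8-en-1-yl]benzene-1,3-diol | CCCCCC[C@H](O)C/C=C\CCCCCCCc1cc(O)cc(O)c1 | target

**Totals and risks**

Total step count: 8. Longest linear sequence: 7 steps (steps 1, 2, 3, 4, 6, 7, 8).

Steps most likely to fail:

Step 6. The aryl group may pass directly from boron to nickel, giving a two-component aryl–alkyl coupling that leaves out the C1–C2 unit. The alkylnickel may undergo β-hydride elimination or reduction, a nickel hydride may migrate or isomerise the C8=C9 double bond, and the free hydroxyl may slow the catalyst. The fallback makes the same C2–C3 bond by known two-component chemistry and leaves no boron to remove. It sets out from 10 and 11: a Suzuki–Miyaura vinylation (Pd(dppf)Cl2, K2CO3, dioxane/H2O, 80 °C) should give 1-ethenyl-3,5-bis(methoxymethoxy)benzene F1. Anti-Markovnikov hydroboration with 9-BBN (THF, rt) should then give 9-{2-[3,5-bis(methoxymethoxy)phenyl]ethyl}-9-borabicyclo[3.3.1]nonane F2, which is not isolated. F2 is joined to iodide 8 by an alkyl–alkyl Suzuki–Miyaura coupling (Pd(PPh3)4, K3PO4, dioxane, 60 °C). The fallback comes back to the route at 15, so step 7 is no longer needed.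

Step 7. The fluoroboronate of a secondary benzylic centre may ionise too slowly, so that protonolysis stalls, and traces of oxygen may divert the C–B bond into C–O oxidation. The fallback cleaves the C–B bond by a radical instead of a polar pathway and uses no thiol, so that the Z-olefin is not isomerised. It sets out from 14: transesterification in the flask with 2-methoxy-1,3,2-benzodioxaborole should give the catechol boronic ester (7S,9Z)-17-(1,3,2-benzodioxaborol-2-yl)-17-[3,5-bis(methoxymethoxy)phenyl]heptadec-9-en-7-ol F3, which is not isolated. A radical chain with 4-tert-butylcatechol as hydrogen-atom donor (di-tert-butyl hyponitrite as initiator, toluene, 70 °C) should then replace boron by hydrogen. The fallback comes back to the route at 15.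

Step 2. The Lewis acid may rearrange or oligomerise the epoxide or open it with halide before the acetylide attacks, and the acetylide may be tied up by boron on warming, which lowers conversion. The fallback reverses the order of the two C–C bond formations and uses no Lewis acid. It sets out from 4 and 2: uncatalysed epoxide opening in DMSO at rt should give (4S)-dec-1-yn-4-ol F4, again without touching the stereocentre. Its dilithium alkoxide–acetylide F5 (n-BuLi, 2 equiv, THF/DMPU, −78 → 0 °C, not isolated) should be alkylated on carbon by 1 at the C–Br end. The fallback comes back to the route at 6.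

Further compounds
F1 | step 6 | 1-ethenyl-3,5-bis(methoxymethoxy)benzene | C=Cc1cc(OCOC)cc(OCOC)c1
F2 | step 6 | 9-{2-[3,5-bis(methoxymethoxy)phenyl]ethyl}-9-borabicyclo[3.3.1]nonane | COCOc1cc(CCB2C3CCCC2CCC3)cc(OCOC)c1
F3 | step 7 | (7S,9Z)-17-(1,3,2-benzodioxaborol-2-yl)-17-[3,5-bis(methoxymethoxy)phenyl]heptadec-9-en-7-ol | CCCCCC[C@H](O)C/C=C\CCCCCCC(B1Oc2ccccc2O1)c1cc(OCOC)cc(OCOC)c1
F4 | step 2 | (4S)-dec-1-yn-4-ol | CCCCCC[C@H](O)CC#C
F5 | step 2 | dilithium (4S)-dec-1-yn-1-id-4-olate | CCCCCC[C@H](O[Li])CC#C[Li]
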